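**Strategy.** The ring (C1 carrying the side chain, C2, C3 the carbinol, C4, C5 bearing OMe, C6 bearing OAc) is a cyclohexa-1,4-diene, and its enol-ether bond C4=C5 is disconnected last. Ring-closing metathesis joins a vinyl group on C3 to a 1-methoxyvinyl group on C6. Both carbinol carbons sit cis on the preformed (Z)-trisubstituted C1=C2 alkene, so one operation closes the six-membered ring and creates the skipped diene under neutral conditions, with all three stereocentres already set. The precursor is an acyclic (Z)-triene carrying both acetates and a C3 tert-butyldimethylsilyl ether, built from (R)-epichlorohydrin, decylmagnesium bromide, acrolein and methyl vinyl ether.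

Key step: step 13

Assumption: the (S,S)-ProPhenol–zinc catalyst is taken to add the alkynyl group to the Si face of acrolein (3R product); this sense is not certain, both mirror-image forms of the ligand are sold, and the configuration would be checked on 9 by Mosher ester analysis and the antipodal ligand used if required.

Step 1
Reactants: 1 (R)-epichlorohydrin [(2R)-2-(chloromethyl)oxirane]; 2 decylmagnesium bromide
Product: 3 (2R)-1-chlorotridecan-2-ol
Conditions: CuI (10 mol%), THF, −40 → 0 °C; aq. NH4Cl
Reagents that add atoms: none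
Why: Copper-catalysed SN2 opening of the epoxide by the Grignard reagent occurs at the unsubstituted ring carbon faster than attack at C–Cl, and the stereocentre, which is not a reacting atom, keeps the configuration bought with 1.

Step 2
Reactants: 3 (2R)-1-chlorotridecan-2-ol
Product: 5 (4R)-pentadec-1-yn-4-ol, via (R)-1,2-epoxytridecane 4 (not isolated)
Conditions: LiC≡CH·H2NCH2CH2NH2 (3.5 equiv), DMSO, 0 °C → rt; H2O
Reagents that add atoms: lithium acetylide–ethylenediamine complex, [Li+].[C-]#C.NCCN
Why: The basic acetylide first closes the chlorohydrin to the epoxide (intramolecular Williamson etherification) and a further equivalent opens it at the terminal carbon (SN2 alkynylation of an epoxide), so the carbinol stereocentre is never a reacting centre.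

Step 3
Reactants: 5 (4R)-pentadec-1-yn-4-ol
Product: 6 triethyl{[(4R)-pentadec-1-yn-4-yl]oxy}silane
Conditions: TESCl, imidazole, DMF, 0 °C → rt
Reagents that add atoms: chlorotriethylsilane, CC[Si](Cl)(CC)CC
Why: Standard silylation of a secondary alcohol; the triethylsilyl ether survives the organometallic steps and can later be removed without loss of a tert-butyldimethylsilyl ether.

Step 4
Reactants: 6 triethyl{[(4R)-pentadec-1-yn-4-yl]oxy}silane; 7 acrolein
Product: 9 (3R,7R)-7-[(triethylsilyl)oxy]octadec-1-en-4-yn-3-ol, via alkynyl(methyl)zinc 8 (not isolated)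
Conditions: Me2Zn (3 equiv), (S,S)-ProPhenol (20 mol%), Ph3P=O (40 mol%), toluene, rt; then 7 (3 equiv, slow addition), 0 °C; aq. NH4Cl
Reagents that add atoms: none
Why: Zinc/ProPhenol-catalysed enantioselective alkynylation of an enal, in which the chiral dinuclear zinc catalyst alone (the C7 centre is too remote to matter) directs the alkynyl group to the Si face of acrolein and so sets C3 as (R).

Step 5
Reactants: 9 (3R,7R)-7-[(triethylsilyl)oxy]octadec-1-en-4-yn-3-ol
Product: 11 (3R,4Z,7R)-5-iodo-7-[(triethylsilyl)oxy]octadeca-1,4-dien-3-ol, via cyclic alkenylaluminate 10 (not isolated)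
Conditions: NaAlH2(OCH2CH2OCH3)2 (1.8 equiv), THF, 0 °C → rt; EtOAc; I2, THF, −78 → 0 °C; aq. Na2S2O3, potassium sodium tartrate
Reagents that add atoms: iodine, II
Why: Hydroxyl-directed trans-hydroalumination of the propargylic alcohol places aluminium on the distal alkyne carbon in a five-membered aluminate, and iodinolysis with retention gives the (Z)-iodide with iodine cis to the carbinol carbon; the isolated vinyl group is not reduced.

Step 6
Reactants: 11 (3R,4Z,7R)-5-iodo-7-[(triethylsilyl)oxy]octadeca-1,4-dien-3-ol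
Product: 12 tert-butyl({(3R,4Z,7R)-5-iodo-7-[(triethylsilyl)oxy]octadeca-1,4-dien-3-yl}oxy)dimethylsilane
Conditions: TBSCl, imidazole, DMAP (cat.), DMF, rt
Reagents that add atoms: tert-butyldimethylsilyl chloride, CC(C)(C)[Si](C)(C)Cl
Why: Standard silylation of the doubly allylic alcohol under non-acidic conditions, giving the C3 protecting group that is carried to the last step.

Step 7
Reactants: 12 tert-butyl({(3R,4Z,7R)-5-iodo-7-[(triethylsilyl)oxy]octadeca-1,4-dien-3-yl}oxy)dimethylsilane
Product: 14 (2Z,4R)-4-[(tert-butyldimethylsilyl)oxy]-N-methoxy-N-methyl-2-{(2R)-2-[(triethylsilyl)oxy]tridecyl}hexa-2,5-dienamide, via (Z)-alkenyllithium 13 (not isolated)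
Conditions: t-BuLi (2.1 equiv), Et2O, −78 °C, 10 min; ClC(O)N(OMe)Me (1.5 equiv), −78 → −20 °C; aq. NH4Cl
Reagents that add atoms: N-methoxy-N-methylcarbamoyl chloride, CON(C)C(Cl)=O
Why: Iodine–lithium exchange with retention of alkene geometry followed by acylation with the carbamoyl chloride (Weinreb amide synthesis); ether as solvent, −78 °C and immediate trapping are chosen to suppress 1,4-migration of silicon from oxygen to the lithiated carbon.

Step 8
Reactants: 14 (2Z,4R)-4-[(tert-butyldimethylsilyl)oxy]-N-methoxy-N-methyl-2-{(2R)-2-[(triethylsilyl)oxy]tridecyl}hexa-2,5-dienamide; 15 methyl vinyl ether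
Product: 17 (4Z,6R)-6-[(tert-butyldimethylsilyl)oxy]-2-methoxy-4-{(2R)-2-[(triethylsilyl)oxy]tridecyl}octa-1,4,7-trien-3-one, via 1-methoxyvinyllithium 16 (not isolated)
Conditions: 15 (4 equiv), t-BuLi (2 equiv), THF, −78 → 0 °C; then 14, −78 °C; aq. NH4Cl
Reagents that add atoms: none
Why: α-Lithiation of methyl vinyl ether gives an acyl-anion equivalent that adds once to the Weinreb amide, whose chelated tetrahedral intermediate collapses to the ketone only on work-up (Weinreb ketone synthesis); this avoids a configurationally labile (Z)-enal and a separate oxidation.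

Step 9
Reactants: 17 (4Z,6R)-6-[(tert-butyldimethylsilyl)oxy]-2-methoxy-4-{(2R)-2-[(triethylsilyl)oxy]tridecyl}octa-1,4,7-trien-3-one
Product: 18 (4Z,6R)-6-[(tert-butyldimethylsilyl)oxy]-4-[(2R)-2-hydroxytridecyl]-2-methoxyocta-1,4,7-trien-3-one
Conditions: HF·pyridine, pyridine, THF, 0 °C; aq. NaHCO3
Reagents that add atoms: none
Why: Pyridine-buffered HF cleaves the triethylsilyl ether far faster than the secondary tert-butyldimethylsilyl ether, and the protecting-group exchange is placed here because the enol ether is conjugated with the ketone and therefore not acid-labile at this stage.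

Step 10
Reactants: 18 (4Z,6R)-6-[(tert-butyldimethylsilyl)oxy]-4-[(2R)-2-hydroxytridecyl]-2-methoxyocta-1,4,7-trien-3-one
Product: 19 (4Z,6R)-4-[(2R)-2-acetoxytridecyl]-6-[(tert-butyldimethylsilyl)oxy]-2-methoxyocta-1,4,7-trien-3-one
Conditions: Ac2O, pyridine, DMAP (cat.), CH2Cl2, 0 °C → rt
Reagents that add atoms: acetic anhydride, CC(=O)OC(C)=O
Why: DMAP-catalysed acetylation of the only free hydroxyl group installs the side-chain acetate after the last organolithium step.

Step 11
Reactants: 19 (4Z,6R)-4-[(2R)-2-acetoxytridecyl]-6-[(tert-butyldimethylsilyl)oxy]-2-methoxyocta-1,4,7-trien-3-one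
Product: 20 (3S,4Z,6R)-4-[(2R)-2-acetoxytridecyl]-6-[(tert-butyldimethylsilyl)oxy]-2-methoxyocta-1,4,7-trien-3-ol
Conditions: 2-methyl-CBS-oxazaborolidine (0.5 equiv, enantiomer chosen for the 3S configuration of 20), catecholborane (2 equiv), toluene, −78 °C; MeOH, then pH 7 buffer
Reagents that add atoms: none
Why: Corey–Bakshi–Shibata reduction of an enone, in which the ketone binds to the catalyst anti to its larger substituent (the branched (Z)-trisubstituted alkenyl group, with 1-methoxyvinyl as the small group), so that one enantiomer of the catalyst should deliver hydride to the face giving the (3S) carbinol (ring C6); catecholborane at −78 °C does not hydroborate the alkenes or reduce the acetate.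

Step 12
Reactants: 20 (3S,4Z,6R)-4-[(2R)-2-acetoxytridecyl]-6-[(tert-butyldimethylsilyl)oxy]-2-methoxyocta-1,4,7-trien-3-ol
Product: 21 (3S,4Z,6R)-4-[(2R)-2-acetoxytridecyl]-6-[(tert-butyldimethylsilyl)oxy]-2-methoxyocta-1,4,7-trien-3-yl acetate
Conditions: Ac2O, Et3N, DMAP (cat.), CH2Cl2, 0 °C; chromatography on Et3N-deactivated silica
Reagents that add atoms: acetic anhydride, CC(=O)OC(C)=O
Why: Base-mediated acetylation of the doubly allylic alcohol under non-acidic conditions leaves the now unconjugated enol ether and the stereocentres untouched.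

Step 13
Reactants: 21 (3S,4Z,6R)-4-[(2R)-2-acetoxytridecyl]-6-[(tert-butyldimethylsilyl)oxy]-2-methoxyocta-1,4,7-trien-3-yl acetate
Product: 22 (2R)-1-{(3S,6S)-6-acetoxy-3-[(tert-butyldimethylsilyl)oxy]-5-methoxycyclohexa-1,4-dien-1-yl}tridecan-2-yl acetate
Conditions: (H2IMes)(PCy3)Cl2Ru=CHPh (second-generation Grubbs catalyst, 10 mol%), 1,4-benzoquinone (20 mol%), toluene (0.005 M), 60 °C
Reagents that add atoms: none
Why: The benzylidene complex initiates at the monosubstituted vinyl group on C3, the only unhindered terminal alkene, and the resulting alkylidene undergoes [2+2] addition to the 1,1-disubstituted 1-methoxyvinyl group with ruthenium bonding to its CH2 terminus, so that cycloreversion of the metallacyclobutane forms C4=C5 and a ruthenium methylidene that turns over with loss of ethylene. The closest known reaction type is ring-closing metathesis of 2-alkoxy-1,n-dienes to cyclic enol ethers. The six-membered ring closes as an ordinary diene ring-closing metathesis whose two reacting carbons become the endocyclic C4=C5 bond, and the (Z)-configured C1=C2 alkene keeps C3 and C6 on the same side, which pre-organises the chain, while being too substituted to enter metathesis itself. No stereocentre is formed, and C3, C6 and the side-chain carbinol are not reacting atoms. The chemoselectivity needed (initiation at vinyl, closure onto the enol ether without carbene formation at its substituted carbon) follows from olefin substitution, and high dilution disfavours dimerisation at the vinyl group. 1,4-Benzoquinone intercepts ruthenium hydrides so that the skipped diene is not isomerised towards an arene.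

Step 14
Reactants: 22 (2R)-1-{(3S,6S)-6-acetoxy-3-[(tert-butyldimethylsilyl)oxy]-5-methoxycyclohexa-1,4-dien-1-yl}tridecan-2-yl acetate
Product: 23 (2R)-1-[(3S,6S)-6-acetoxy-3-hydroxy-5-methoxycyclohexa-1,4-dien-1-yl]tridecan-2-yl acetate (target)
Conditions: Bu4NF/AcOH (1:1, 3 equiv), THF, 0 °C → rt; pH 7 buffer; chromatography on Et3N-deactivated silica
Reagents that add atoms: none
Why: Fluoride-mediated desilylation buffered with acetic acid keeps the medium close to neutral, so the two acetates stay in place and the dienol, which could lose acetic acid or water to form an arene under acid or base, is not exposed to either.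

**Compound list**

1 | (R)-epichlorohydrin | ClC[C@H]1CO1 | starting material
2 | decylmagnesium bromide | CCCCCCCCCC[Mg]Br | starting material
3 | (2R)-1-chlorotridecan-2-ol | CCCCCCCCCCC[C@@H](O)CCl | intermediate
4 | (R)-1,2-epoxytridecane | CCCCCCCCCCC[C@@H]1CO1 | intermediate
5 | (4R)-pentadec-1-yn-4-ol | CCCCCCCCCCC[C@@H](O)CC#C | intermediate
6 | triethyl{[(4R)-pentadec-1-yn-4-yl]oxy}silane | CCCCCCCCCCC[C@@H](O[Si](CC)(CC)CC)CC#C | intermediate
7 | acrolein | C=CC=O | starting material
8 | methyl{(4R)-4-[(triethylsilyl)oxy]pentadec-1-yn-1-yl}zinc | CCCCCCCCCCC[C@@H](O[Si](CC)(CC)CC)CC#C[Zn]C | intermediate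
9 | (3R,7R)-7-[(triethylsilyl)oxy]octadec-1-en-4-yn-3-ol | CCCCCCCCCCC[C@@H](O[Si](CC)(CC)CC)CC#C[C@H](O)C=C | intermediate
10 | sodium cyclic alkenyl(alkoxy)bis(2-methoxyethoxy)aluminate from 9 (Al on C5 and on the C3 oxygen) | CCCCCCCCCCC[C@@H](O[Si](CC)(CC)CC)CC1=C[C@@H](C=C)O[Al-]1(OCCOC)OCCOC.[Na+] | intermediate
11 | (3R,4Z,7R)-5-iodo-7-[(triethylsilyl)oxy]octadeca-1,4-dien-3-ol | CCCCCCCCCCC[C@@H](O[Si](CC)(CC)CC)C/C(I)=C/[C@H](O)C=C | intermediate
12 | tert-butyl({(3R,4Z,7R)-5-iodo-7-[(triethylsilyl)oxy]octadeca-1,4-dien-3-yl}oxy)dimethylsilane | CCCCCCCCCCC[C@@H](O[Si](CC)(CC)CC)C/C(I)=C/[C@H](O[Si](C)(C)C(C)(C)C)C=C | intermediate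
13 | (Z)-alkenyllithium from 12 (Li in place of I) | CCCCCCCCCCC[C@@H](O[Si](CC)(CC)CC)C/C([Li])=C/[C@H](O[Si](C)(C)C(C)(C)C)C=C | intermediate
14 | (2Z,4R)-4-[(tert-butyldimethylsilyl)oxy]-N-methoxy-N-methyl-2-{(2R)-2-[(triethylsilyl)oxy]tridecyl}hexa-2,5-dienamide | CCCCCCCCCCC[C@@H](O[Si](CC)(CC)CC)C/C(=C/[C@H](O[Si](C)(C)C(C)(C)C)C=C)C(=O)N(C)OC | intermediate
15 | methyl vinyl ether | COC=C | starting material
16 | 1-methoxyvinyllithium | [Li]C(=C)OC | intermediate
17 | (4Z,6R)-6-[(tert-butyldimethylsilyl)oxy]-2-methoxy-4-{(2R)-2-[(triethylsilyl)oxy]tridecyl}octa-1,4,7-trien-3-one | CCCCCCCCCCC[C@@H](O[Si](CC)(CC)CC)C/C(=C/[C@H](O[Si](C)(C)C(C)(C)C)C=C)C(=O)C(=C)OC | intermediate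
18 | (4Z,6R)-6-[(tert-butyldimethylsilyl)oxy]-4-[(2R)-2-hydroxytridecyl]-2-methoxyocta-1,4,7-trien-3-one | CCCCCCCCCCC[C@@H](O)C/C(=C/[C@H](O[Si](C)(C)C(C)(C)C)C=C)C(=O)C(=C)OC | intermediate
19 | (4Z,6R)-4-[(2R)-2-acetoxytridecyl]-6-[(tert-butyldimethylsilyl)oxy]-2-methoxyocta-1,4,7-trien-3-one | CCCCCCCCCCC[C@@H](OC(C)=O)C/C(=C/[C@H](O[Si](C)(C)C(C)(C)C)C=C)C(=O)C(=C)OC | intermediate
20 | (3S,4Z,6R)-4-[(2R)-2-acetoxytridecyl]-6-[(tert-butyldimethylsilyl)oxy]-2-methoxyocta-1,4,7-trien-3-ol | CCCCCCCCCCC[C@@H](OC(C)=O)C/C(=C/[C@H](O[Si](C)(C)C(C)(C)C)C=C)[C@H](O)C(=C)OC | intermediate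
21 | (3S,4Z,6R)-4-[(2R)-2-acetoxytridecyl]-6-[(tert-butyldimethylsilyl)oxy]-2-methoxyocta-1,4,7-trien-3-yl acetate | CCCCCCCCCCC[C@H](C/C(=C/[C@H](O[Si](C)(C)C(C)(C)C)C=C)[C@H](OC(C)=O)C(=C)OC)OC(C)=O | intermediate
22 | (2R)-1-{(3S,6S)-6-acetoxy-3-[(tert-butyldimethylsilyl)oxy]-5-methoxycyclohexa-1,4-dien-1-yl}tridecan-2-yl acetate | CCCCCCCCCCC[C@H](CC1=C[C@H](O[Si](C)(C)C(C)(C)C)C=C(OC)[C@H]1OC(C)=O)OC(C)=O | intermediate
23 | (2R)-1-[(3S,6S)-6-acetoxy-3-hydroxy-5-methoxycyclohexa-1,4-dien-1-yl]tridecan-2-yl acetate | CCCCCCCCCCC[C@H](CC1=C[C@H](O)C=C(OC)[C@H]1OC(C)=O)OC(C)=O | target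

**Step count.** Total: 14 steps. Longest linear sequence: 14 steps (from 1 to 23).

**Steps most likely to fail**

Step 13 (ring-closing metathesis). Closure onto the hindered, electron-rich 1,1-disubstituted enol ether may be slow, so that the alkylidene formed at the vinyl group dimerises or the catalyst decays first; ruthenium-hydride-induced double-bond migration followed by loss of acetic acid to an arene is the other danger. The fallback sets out from alcohol 20 and closes the ring before the second acetylation. With (H2IMes)(PCy3)Cl2Ru=CHPh and 1,4-benzoquinone in toluene at 40 °C, the free allylic hydroxyl group at C6 is expected to speed up reaction of the neighbouring enol-ether alkene with the alkylidene and should give (2R)-1-{(3S,6S)-3-[(tert-butyldimethylsilyl)oxy]-6-hydroxy-5-methoxycyclohexa-1,4-dien-1-yl}tridecan-2-yl acetate F1. Acetylation of F1 (Ac2O, Et3N, DMAP, CH2Cl2, 0 °C) returns to the route at 22.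

Step 11 (Corey–Bakshi–Shibata reduction). Facial discrimination may be poor because both ketone substituents are alkenyl groups, and coordination of the methoxy oxygen could override the steric model. The fallback sets out from ketone 19 and gives up reagent control. Luche reduction (NaBH4, CeCl3·7H2O, MeOH, −78 °C) should give 20 together with its C3 epimer, (3R,4Z,6R)-4-[(2R)-2-acetoxytridecyl]-6-[(tert-butyldimethylsilyl)oxy]-2-methoxyocta-1,4,7-trien-3-ol F2. The two diastereomers are separated on Et3N-deactivated silica; 20 re-enters the route at step 12, and F2 is oxidised back to 19 with Dess–Martin periodinane (NaHCO3-buffered) and recycled.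

Step 4 (alkynylation of acrolein). Acrolein may polymerise under the Lewis-acidic zinc conditions, giving low conversion, and incomplete or reversed facial control would give C3 epimers that are unlikely to be separable. The fallback sets out from 6. Deprotonation with n-BuLi (THF, −78 °C) and addition to acrolein gives the C3-epimeric alcohol (3RS,7R)-7-[(triethylsilyl)oxy]octadec-1-en-4-yn-3-ol F3. Sharpless kinetic resolution (Ti(OiPr)4, D-(−)-diisopropyl tartrate, t-BuOOH, 4 Å sieves, CH2Cl2, −20 °C) should epoxidise the (3S) epimer selectively to (2S,3R,7R)-1,2-epoxy-7-[(triethylsilyl)oxy]octadec-4-yn-3-ol F4 and leave 9, which is separated by chromatography and re-enters the route at step 5.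

**Further compounds**

F1 | step 13 | (2R)-1-{(3S,6S)-3-[(tert-butyldimethylsilyl)oxy]-6-hydroxy-5-methoxycyclohexa-1,4-dien-1-yl}tridecan-2-yl acetate | CCCCCCCCCCC[C@H](CC1=C[C@H](O[Si](C)(C)C(C)(C)C)C=C(OC)[C@H]1O)OC(C)=O
F2 | step 11 | (3R,4Z,6R)-4-[(2R)-2-acetoxytridecyl]-6-[(tert-butyldimethylsilyl)oxy]-2-methoxyocta-1,4,7-trien-3-ol | CCCCCCCCCCC[C@@H](OC(C)=O)C/C(=C/[C@H](O[Si](C)(C)C(C)(C)C)C=C)[C@@H](O)C(=C)OC
F3 | step 4 | (3RS,7R)-7-[(triethylsilyl)oxy]octadec-1-en-4-yn-3-ol (C3 epimers) | CCCCCCCCCCC[C@@H](O[Si](CC)(CC)CC)CC#CC(O)C=C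
F4 | step 4 | (2S,3R,7R)-1,2-epoxy-7-[(triethylsilyl)oxy]octadec-4-yn-3-ol | CCCCCCCCCCC[C@@H](O[Si](CC)(CC)CC)CC#C[C@@H](O)[C@@H]1CO1
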